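All runs come from a simulation with made-up constants.

I have to choose the charge of G for the next flask, and I want E through within 3.0 min without paying for more catalyst than that takes.

common to all: E 0.044 M; X 2.8 mM (held)
- south: G 0.052 mM; run made earlier
- north: G 0.24 mM; run made earlier
- south-east: G 0.92 mM; run made earlier
- beta: G 0.060 mM; time 3.0 min
- theta: G 0.12 mM; time 3.0 min
- eta: G 0.20 mM; time 3.0 min
- zeta: G 0.40 mM; time 3.0 min
- epsilon: G 0.80 mM; time 3.0 min

- south (time / s: D / %): 10.0: 1.3; 25.0: 3.6; 40.0: 5.7; 60.0: 9.4; 90.0: 13.6
- north (time / s: D / %): 20.0: 13.0; 40.0: 25.7; 50.0: 32.1; 80.0: 50.6; 90.0: 57.2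
- south-east (time / s: D / %): 10.0: 17.7; 15.0: 27.4; 25.0: 46.3; 50.0: 86.7; 90.0: 100.0

(readings scatter by 0.3 percentage points)

- at the start none of Z is dissolved
- the analysis behind the earlier runs scatters by 0.3 percentage points, standard deviation
- steps thought possible: X <-> Z; Q -> G + D; Z + L -> Q; E + G -> L
- "hardly changes" means that all values lie within two and a half points (for a concentration: within two and a half percent of the largest)
- a step back or a flat step of under half a point counts as no turn

1. amount of D at the end, in percent of the E charged for beta, theta, eta, zeta, epsilon, in this order
2. how the row runs (falls, then rises / hardly changes / falls all the way / rises all the way / rises, then falls)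

My zero of the scale is the strictly proportional flask, in which each G keeps the pace of the south run whatever the charge. The south run, with 0.052 mM of G, has turned 13.6% of its E into D at 90.0 s. Scaled by time and charge, that reading gives 0.191 mM, and I call this the proportional charge: the G that takes the whole of E through in the time if each G keeps the south pace.

The two runs with more G read less than that scale. The north run shows 57.2% at 90.0 s, less than the 62.8% of proportion, a ratio of 91.1%. The south-east run shows 46.3% at 25.0 s, less than the 66.8% of proportion, a ratio of 69.3%. So the proportional charge is too little, and I must charge above it.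

Eta stands at 105% of the proportional charge. With the north ratio I reckon 95.7% of E through in eta, which is short of the whole, so I do not choose eta. Zeta is twice the proportional charge, and even with the south-east ratio I reckon for zeta a pace worth 145% of the E charged over the time, which leaves a margin, so I charge zeta.

The forecast gives 31%, 60%, 90%, 100% and 100%, and so rises all the way, and it says: “Nothing suggests loss of D, so the row rises and then plateaus.” On eta it stands lower than my figure.

The flasks give 30.9%, 58.3%, 86.0%, 100% and 100%: rises all the way.

    X ⇌ Z, rate k1*(csat - [Z]) (kL = 0.504 s⁻¹)
    Q → G + D (k = 2.29 s⁻¹)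
    Z + L → Q (k = 1790 M⁻¹ s⁻¹)
    E + G → L (k = 192 M⁻¹ s⁻¹)

Beta, at 31.4% of the proportional charge, gives 30.9%. Eta, at 105% of it, gives 86.0%, with 13.8% of E left. Zeta has 0.0434% left of E, the limiting reagent, at 3.0 min. What holds beta down is the time given: it has 69.0% of E left at the end, and its D reaches >99.9% after ten times as long. At 30.0 min the rise in the row is gone, with eta at 100% and epsilon at 100%.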